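Beta carries more G than zeta, 120 mM against 40 mM, and after 4.00 min it has made more L, 26.8 % against 9.7 %. The ratio of those readings, 2.76, lies near the ratio of the charges, 3.00, so I take the rate as proportional to G.

| flask | E | G | remark | time |
|---|---|---|---|---|
| beta | 2 mM | 120 mM | run made earlier |  |
| zeta | 2 mM | 40 mM | run made earlier |  |
| violet | 2.0 mM | 80.0 mM |  | 4.0 h |
| teal | 6.0 mM | 80.0 mM |  | 4.0 h |
| grey | 20 mM | 80.0 mM |  | 4.0 h |
| ochre | 60 mM | 80.0 mM |  | 4.0 h |
| amber | 200 mM | 80.0 mM |  | 4.0 h |

| run | time / min | L / % |
|---|---|---|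
| beta | 4.00 | 26.8 |
| beta | 6.00 | 36.3 |
| beta | 10.0 | 48.3 |
| beta | 20.0 | 63.0 |
| beta | 30.0 | 69.0 |
| beta | 50.0 | 71.9 |
| zeta | 4.00 | 9.7 |
| zeta | 6.00 | 14.4 |
| zeta | 10.0 | 21.0 |
| zeta | 20.0 | 33.8 |
| zeta | 30.0 | 42.5 |
| zeta | 50.0 | 53.7 |

(standard deviation of a reading: 0.3 percentage points)

1. [L] at the end for violet, teal, grey, ochre, amber, in this order
2. the shape of the row from first to last (hardly changes / falls all the way / rises, then falls / falls, then rises / rises all the way)

Beta is flattening, and I read 71.9 % from its last point, with a scatter of 0.3 percentage points. I call this f, the keeping share: the fraction of the E taken up by G that stands as L once the flask stops changing. Zeta is still climbing, so its readings do not test f, and I assume f holds at every charge here.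

Two extreme flasks can be done in the head, if one E takes one G. In violet, E can use at most 2.50 % of the G, so I freeze G. I then treat each step as pseudo-first-order, so that fractions of the charge do not depend on its size, and I expect L to be f of the E charge, 1.44 mM. In amber, I take G as the limiting reagent, its charge being smaller than that of E: the fraction of E that G can take up is 0.400, so I expect L at 28.8 % of the E charge, or 57.5 mM.

Teal, grey and ochre lie between, with E still charged below G even in ochre, so I expect 4.31 mM, 14.4 mM and 43.1 mM. Scaling beta's 50.0 min to the G charge gives 75.0 min, shorter than 4.0 h. Scaled to the 20.0 mM of G that I reckon left at ochre's end, it gives 300 min, longer than 4.0 h, so ochre may stand slightly low.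

The forecast says “Selectivity therefore seems better at high E” and gives 1.44 mM, 4.8 mM, 17.5 mM, 55 mM, 77 mM, rises all the way. Its ochre value is higher than mine, and so is its amber value.

The flask gives 1.44 mM, 4.32 mM, 14.4 mM, 42.6 mM, 57.6 mM, rises all the way.

    E + G → L + D (k = 0.0130 L mol⁻¹ s⁻¹)
    E ⇌ J (K = 0.250, k = 9.90 × 10⁻⁴ s⁻¹)
    L ⇌ X (K = 0.390, k = 4.20 × 10⁻⁴ s⁻¹)

At 4.00 h, amber has 0 % of its G left and holds L at 28.8 % and X at 11.2 % of the E charged. In amber, f times the G charge gives 57.5 mM, and the flask holds 57.6 mM. In ochre, f times the E charge gives 43.1 mM, and the flask holds 42.6 mM, with 1.07 % of its E left at 4.00 h.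

Readings and results come from a simulation on assumed constants, and the scatter is random.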